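Readings and results stem from a simulated flask on assumed constants, noise included.

Slowness is not the trouble in these flasks. The product takes days to climb, yet the midnight run reads 48.9 % at 6.00 d and 48.2 % at 10.0 d, so you should ask where it stops.

| flask | solid substrate | protic impurity | solid reagent | remark | time |
|---|---|---|---|---|---|
| summer | 1.1 M | 0.77 M | 1.39 M | run made earlier |  |
| noon | 1.7 M | 0.77 M | 1.39 M | run made earlier |  |
| midnight | 0.77 M | 0.77 M | 2.1 M | run made earlier |  |
| flask | 0.77 M | 0.770 M | 1.39 M |  | 8.0 d |

- summer (time / d: product / %): 0.833: 5.3; 1.67: 11.3; 2.50: 17.9; 5.00: 32.1; 10.0: 31.6
- noon (time / d: product / %): 2.08: 7.3; 4.00: 20.8; 6.00: 21.0; 8.00: 19.1; 10.0: 20.7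
- midnight (time / d: product / %): 2.08: 20.8; 4.00: 41.6; 6.00: 48.9; 8.00: 49.8; 10.0: 48.2

(scatter of a reading: 1 percentage point)

* product at 8.0 d, in percent of the solid substrate charged
* the change that raises the amount of product at 8.0 d, in percent of the solid substrate charged most ("none" if none brings more than 2 percentage points) (beta / theta / eta / gamma / none)
* amount of product at 8.0 d, in percent of the solid substrate charged, after eta

- beta: doubling the solubility of the solid substrate, all else as stated
- theta: doubling the dissolution coefficient of the solid substrate, all else as stated
- eta: doubling the dissolution coefficient of the solid reagent, all else as stated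
- gamma: doubling the solubility of the solid reagent, all else as stated

Start with the balance of the coupling partner. Protic impurity quenches it one for one, so this flask holds 0.620 M of spare reagent, meaning the solid reagent charged minus the protic impurity charged. Once that impurity is consumed and the solid reagent has dissolved, [product] + [coupling partner] equals the spare reagent. It is this flask's limiting reagent, below the 0.77 M of solid substrate.

The summer run has the same spare reagent, 0.620 M, and so does the noon run. Their product stands at 0.353 M and 0.352 M, although noon holds more solid substrate. Leftover solid evidently holds [dissolved substrate] at one level in both.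

This gives two ways to the flask. If solid substrate remains, the flask repeats that product. If it dissolves completely, take the summer ratio [product]/([dissolved substrate][coupling partner]) as 1.77 /M and solve the balance.

| Flask's solid substrate | Product |
|---|---|
| still present | 45.9 % |
| wholly dissolved | 37.2 % |

They part, and each cheats. The first assumes solid remains. The second counts all the summer substrate as dissolved, which noon contradicts, so its ratio reads low. I therefore commit to the middle, 41.5 %, for the flask and after eta. The changes offered touch the solids, through their solubility or their dissolution. If both solids have dissolved and the plateau has been reached by 8.0 d, as the midnight run's product had by 6.00 d, these changes leave the balance and the ratio as they are, so I choose none; that choice rests on this condition.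

The forecast, which differs, gives 47 %, gamma and 47 %: “Only higher partner concentration shifts the equilibrium”.

The flask gives 41.1 %, best change none, and 41.1 % after eta, with 0 % solid substrate and 0 % solid reagent left at 8.00 d.

    coupling partner + protic impurity → quenched reagent (k = 1.10 × 10⁻⁴ /M/s)
    solid substrate ⇌ dissolved substrate, rate k2*(cs2 - [dissolved substrate]) while solid is left; crystals form when [dissolved substrate] > cs2 (solubility = 0.550 M, k = 2.00 × 10⁻⁴ /s)
    dissolved substrate + coupling partner ⇌ product (K = 2.30 /M, k = 2.50 × 10⁻⁵ /M/s)
    solid reagent ⇌ coupling partner, rate k4*(cs4 - [coupling partner]) while solid is left; crystals form when [coupling partner] > cs4 (solubility = 0.410 M, k = 2.00 × 10⁻⁵ /s)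

There, product 0.317 M plus partner 0.303 M returns the spare reagent, 0.620 M. In the neighbour with 1.3 M of solid substrate, the spare reagent is unchanged and solid should remain, so the summer product gives 27.2 %. That flask gives 26.6 %, with 31.1 % solid substrate left.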